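**Retrosynthetic overview**
1. Idiadione ⇒ C25 bis(skipped enyne). Both carbonyl groups are unmasked in the last step from two internal alkynes, by a double regioselective C–N bond formation (CuH hydroamination) followed by enamine hydrolysis.
2. C25 diyne ⇒ 3-methylbut-1-yne + a chiral C10 enynol + a C10 furyl allylic alcohol, joined by two allyl–alkynyl couplings (copper acetylide, SN2).
3. Chiral enynol ⇒ (S)-citronellal. CH2CHO becomes C≡CH with no change in carbon count, followed by E-selective SeO2 allylic hydroxylation. The only stereocentre is bought in.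
4. Furyl allylic alcohol ⇒ perillene ⇒ 3-bromofuran + homoprenyl bromide (Kumada coupling), followed by the same SeO2 hydroxylation.
5. Rings: none is formed. The furan is carried through from 3-bromofuran.

Assumption: the stereodescriptor in the SMILES corresponds to (10S). This is the same spatial arrangement as in (S)-(−)-citronellal, which is taken as commercial in at least 96% ee.

**Step 1**
Reactants: 1 5-bromo-2-methylpent-2-ene; 2 3-bromofuran
Product: 4 perillene = 3-(4-methylpent-3-en-1-yl)furan, via Grignard reagent 3 (not isolated)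
Conditions: 1, Mg, THF, 35 °C; then 2, NiCl2(dppp) (2 mol %), THF, 50 °C
Reagents that add atoms: magnesium, [Mg] (in 3 only; 4 holds atoms of 1 and 2 alone)
Why: Kumada–Corriu cross-coupling, in which zerovalent nickel inserts into the C3–Br bond of 2, the primary homoallylic Grignard transmetalates, and the chelating dppp ligand makes reductive elimination faster than β-hydride elimination; no stereocentre is involved.

**Step 2**
Reactants: 4 perillene
Product: 5 (2E)-5-(furan-3-yl)-2-methylpent-2-en-1-ol
Conditions: SeO2 (0.3 equiv), t-BuOOH (2.5 equiv, decane), CH2Cl2, 0 °C, stopped at about 70% conversion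
Reagents that add atoms: tert-butyl hydroperoxide, CC(C)(C)OO (terminal oxygen source, passed on through SeO2, O=[Se]=O)
Why: Catalytic SeO2/t-BuOOH allylic oxidation (ene reaction, then [2,3]-sigmatropic shift) hydroxylates only the methyl group trans to the chain of a trisubstituted alkene, which fixes the E geometry, and the furan survives at 0 °C and partial conversion.

**Step 3**
Reactants: 6 (S)-(−)-citronellal
Product: 8 (3S)-3,7-dimethyloct-6-en-1-yne, via enol nonaflate 7 (not isolated)
Conditions: n-C4F9SO2F (1.2 equiv), P2-Et phosphazene base (2.5 equiv), DMF, −10 → 23 °C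
Reagents that add atoms: nonafluorobutane-1-sulfonyl fluoride, O=S(=O)(F)C(F)(F)C(F)(F)C(F)(F)C(F)(F)F (in 7 only; 8 holds atoms of 6 alone)
Why: One-pot enol sulfonylation and E2 elimination of the 1-alkenyl nonaflate turns CH2CHO into C≡CH; an aldehyde-derived nonaflate can only lose its vinylic hydrogen, so no allene forms, and the base is too weak to remove the propargylic C–H, so the (S) centre is kept.

**Step 4**
Reactants: 8 (3S)-3,7-dimethyloct-6-en-1-yne
Product: 9 (2E,6S)-2,6-dimethyloct-2-en-7-yn-1-ol
Conditions: SeO2 (0.3 equiv), t-BuOOH (2.5 equiv, decane), CH2Cl2, 0 °C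
Reagents that add atoms: tert-butyl hydroperoxide, CC(C)(C)OO (terminal oxygen source, passed on through SeO2, O=[Se]=O)
Why: The same SeO2 ene/[2,3] allylic oxidation applies; the electron-rich trisubstituted alkene reacts much faster than the propargylic C–H of the terminal alkyne, the E-CH2OH group is set by the [2,3] shift, and the stereocentre is untouched.

**Step 5**
Reactants: 5 (2E)-5-(furan-3-yl)-2-methylpent-2-en-1-ol; 9 (2E,6S)-2,6-dimethyloct-2-en-7-yn-1-ol
Product: 12 (2E,6S,10E)-13-(furan-3-yl)-2,6,10-trimethyltrideca-2,10-dien-7-yn-1-ol, via allylic mesylate 10 (not isolated), via allylic bromide 11 (not isolated)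
Conditions: 5 (1.10 equiv), Ms2O (1.05 equiv), i-Pr2NEt (1.4 equiv), THF, −30 °C; LiBr (2 equiv), 0 °C; then 9 (1.0 equiv), CuI (10 mol %), K2CO3 (3 equiv), DMF, 23 °C, Ar
Reagents that add atoms: methanesulfonic anhydride, CS(=O)(=O)OS(C)(=O)=O (in 10 only); lithium bromide, [Li+].[Br-] (in 11 only); 12 holds atoms of 5 and 9 alone
Why: Mesylation and SN2 bromide displacement give the labile primary allylic bromide without transposition, and it is consumed in the same flask by copper-catalysed allylation of a terminal alkyne (Jeffery-type coupling through a copper acetylide) at the unhindered CH2, so the E alkene is kept and the free hydroxyl of 9 is inert to K2CO3, Ms2O being the limiting reagent.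

**Step 6**
Reactants: 12 (2E,6S,10E)-13-(furan-3-yl)-2,6,10-trimethyltrideca-2,10-dien-7-yn-1-ol; 13 3-methylbut-1-yne
Product: 16 3-[(3E,8S,11E)-4,8,12,16-tetramethylheptadeca-3,11-diene-6,14-diyn-1-yl]furan, via allylic mesylate 14 (not isolated), via allylic bromide 15 (not isolated)
Conditions: Ms2O (1.1 equiv), i-Pr2NEt (1.4 equiv), THF, −30 °C; LiBr (2 equiv), 0 °C; then 13 (3 equiv), CuI (10 mol %), K2CO3 (3 equiv), DMF, 23 °C, sealed flask, Ar
Reagents that add atoms: methanesulfonic anhydride, CS(=O)(=O)OS(C)(=O)=O (in 14 only); lithium bromide, [Li+].[Br-] (in 15 only); 16 holds atoms of 12 and 13 alone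
Why: The same mesylate/bromide activation and copper-catalysed SN2 allylation of a terminal alkyne is used; 12 has no terminal alkyne left, so it cannot couple with itself, and K2CO3 is too weak to isomerise the skipped enynes or the propargylic stereocentre.

**Step 7**
Reactants: 16 3-[(3E,8S,11E)-4,8,12,16-tetramethylheptadeca-3,11-diene-6,14-diyn-1-yl]furan
Product: 18 idiadione = (6E,10S,14E)-17-(furan-3-yl)-2,6,10,14-tetramethylheptadeca-6,14-diene-4,12-dione, via bis-enamine 17 (not isolated)
Conditions: Cu(OAc)2 (10 mol %), (R)-DTBM-SEGPHOS (11 mol %), (EtO)2MeSiH (5 equiv), morpholin-4-yl benzoate (2.6 equiv, syringe pump, 6 h), THF, 40 °C; then AcOH/NaOAc buffer (pH 5), THF–H2O, 0 °C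
Reagents that add atoms: water, O (both carbonyl oxygens of 18); morpholin-4-yl benzoate, O=C(ON1CCOCC1)c1ccccc1 (morpholine units of 17 only)
Why: Proposed new method: a two-fold, sterically steered CuH hydroamination of unactivated dialkyl alkynes, used as a regiocontrolled formal hydration; LCuH (monovalent copper, L = DTBM-SEGPHOS) adds syn across each triple bond, the very bulky LCu unit going to the carbon that bears the slim, inductively withdrawing allylic CH2 and hydride going to the carbon next to the α-branched CH(CH3) group; the alkenylcopper is aminated with retention by the N–O electrophile (the key C–N bonds) and the silane regenerates LCuH from the copper benzoate; the E-enamines are then hydrolysed at pH 5 by kinetic C-protonation to the β,γ-unsaturated ketones; the ligand creates no stereocentre, the existing centre ends up β to the carbonyl and cannot epimerise, trisubstituted alkenes and the furan are inert to LCuH, and the 1,6-enyne cycloisomerisation that π-acid hydration catalysts (Au, Pt, Hg salts) would trigger is avoided; closest known reaction type: CuH-catalysed hydroamination of aryl-substituted internal alkynes with O-benzoylhydroxylamines to give E-enamines, together with CuH semireduction of dialkyl alkynes, neither of which has been shown on unsymmetrical dialkyl alkynes or skipped enynes.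

**Compound list**
1 | 5-bromo-2-methylpent-2-ene (homoprenyl bromide) | CC(C)=CCCBr | starting material
2 | 3-bromofuran | Brc1ccoc1 | starting material
3 | (4-methylpent-3-en-1-yl)magnesium bromide | CC(C)=CCC[Mg]Br | intermediate
4 | perillene, 3-(4-methylpent-3-en-1-yl)furan | CC(C)=CCCc1ccoc1 | intermediate
5 | (2E)-5-(furan-3-yl)-2-methylpent-2-en-1-ol | OC/C(C)=C/CCc1ccoc1 | intermediate
6 | (S)-(−)-citronellal, (3S)-3,7-dimethyloct-6-enal | C[C@@H](CCC=C(C)C)CC=O | starting material
7 | (3S)-3,7-dimethylocta-1,6-dien-1-yl nonafluorobutane-1-sulfonate (E/Z mixture at C1=C2) | C[C@@H](CCC=C(C)C)C=COS(=O)(=O)C(F)(F)C(F)(F)C(F)(F)C(F)(F)F | intermediate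
8 | (3S)-3,7-dimethyloct-6-en-1-yne | C[C@@H](CCC=C(C)C)C#C | intermediate
9 | (2E,6S)-2,6-dimethyloct-2-en-7-yn-1-ol | C[C@@H](CC/C=C(\C)CO)C#C | intermediate
10 | (2E)-5-(furan-3-yl)-2-methylpent-2-en-1-yl methanesulfonate | CS(=O)(=O)OC/C(C)=C/CCc1ccoc1 | intermediate
11 | 3-[(3E)-5-bromo-4-methylpent-3-en-1-yl]furan | BrC/C(C)=C/CCc1ccoc1 | intermediate
12 | (2E,6S,10E)-13-(furan-3-yl)-2,6,10-trimethyltrideca-2,10-dien-7-yn-1-ol | C[C@@H](CC/C=C(\C)CO)C#CC/C(C)=C/CCc1ccoc1 | intermediate
13 | 3-methylbut-1-yne | CC(C)C#C | starting material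
14 | (2E,6S,10E)-13-(furan-3-yl)-2,6,10-trimethyltrideca-2,10-dien-7-yn-1-yl methanesulfonate | C[C@@H](CC/C=C(\C)COS(C)(=O)=O)C#CC/C(C)=C/CCc1ccoc1 | intermediate
15 | 3-[(3E,8S,11E)-13-bromo-4,8,12-trimethyltrideca-3,11-dien-6-yn-1-yl]furan | C[C@@H](CC/C=C(\C)CBr)C#CC/C(C)=C/CCc1ccoc1 | intermediate
16 | 3-[(3E,8S,11E)-4,8,12,16-tetramethylheptadeca-3,11-diene-6,14-diyn-1-yl]furan | C[C@@H](CC/C=C(\C)CC#CC(C)C)C#CC/C(C)=C/CCc1ccoc1 | intermediate
17 | (3E,6E,10S,11E,14E)-17-(furan-3-yl)-2,6,10,14-tetramethyl-4,12-di(morpholin-4-yl)heptadeca-3,6,11,14-tetraene (bis-enamine) | CC(C)/C=C(N1CCOCC1)\C/C(C)=C/CC[C@H](C)/C=C(N1CCOCC1)\C/C(C)=C/CCc1ccoc1 | intermediate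
18 | idiadione, (6E,10S,14E)-17-(furan-3-yl)-2,6,10,14-tetramethylheptadeca-6,14-diene-4,12-dione | C/C(=C\CC[C@H](C)CC(=O)C/C(C)=C/CCc1ccoc1)CC(=O)CC(C)C | target

**Step count**
- Total steps: 7.
- Longest linear sequence: 5 (steps 1, 2, 5, 6, 7, or equally steps 3, 4, 5, 6, 7).

**Three steps most likely to fail**

**Step 7 (the proposed new step).**
- Risks: hydrocupration of a dialkyl alkyne may be slower than reduction of the N–O reagent by LCuH; regiocontrol may fall below about 10:1 per alkyne; some conjugation of the enones may occur on hydrolysis.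
- Fallback (known chemistry): it sets out from 16 and comes back at 18. Dicyclohexylborane (2.2 equiv, THF, 0 °C) hydroborates internal alkynes far faster than trisubstituted alkenes. It places boron on the less hindered alkyne carbon, the one next to the allylic CH2. This gives (3Z,6E,10S,11Z,14E)-4,12-bis(dicyclohexylboryl)-17-(furan-3-yl)-2,6,10,14-tetramethylheptadeca-3,6,11,14-tetraene F1. Oxidation with NaBO3·4H2O in THF–water at 0 to 23 °C turns each C–B bond into an enol and hence into the ketone, which is 18. This is the textbook hydroboration–oxidation of an unsymmetrical internal alkyne.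

**Step 3.**
- Risks: aldol self-condensation of the aldehyde under the strong base, and incomplete elimination of the nonaflate.
- Fallback: it sets out from 6 and comes back at 8. Hydrazine hydrate (EtOH, 0 °C) gives (S)-citronellal hydrazone F2. Iodine and Et3N in THF (Barton-type hydrazone iodination) give (6S)-8,8-diiodo-2,6-dimethyloct-2-ene F3 with loss of nitrogen. KOt-Bu (3 equiv) is used in THF rather than DMSO, so that the alkyne does not migrate. At 0 to 23 °C it removes two HI by way of (3S)-1-iodo-3,7-dimethylocta-1,6-diene F4 and delivers 8.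

**Step 2.**
- Risks: oxidative damage to the furan, over-oxidation to the enal, and a low yield.
- Fallback: it sets out from 1 (and uses 2) and comes back at 5, so the furan never meets SeO2.
  - The SeO2/t-BuOOH hydroxylation is run on 1 and gives (2E)-5-bromo-2-methylpent-2-en-1-ol F5.
  - TBSCl and imidazole give tert-butyl{[(2E)-5-bromo-2-methylpent-2-en-1-yl]oxy}dimethylsilane F6.
  - Iodine-activated zinc dust in DMA at 60 °C inserts to give {(3E)-5-[(tert-butyldimethylsilyl)oxy]-4-methylpent-3-en-1-yl}zinc bromide F7.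
  - Negishi coupling with 2 (Pd(OAc)2, SPhos, THF, 40 °C) gives tert-butyl{[(2E)-5-(furan-3-yl)-2-methylpent-2-en-1-yl]oxy}dimethylsilane F8.
  - Bu4NF in THF then frees 5.

**Further compounds**
F1 | step 7 | (3Z,6E,10S,11Z,14E)-4,12-bis(dicyclohexylboryl)-17-(furan-3-yl)-2,6,10,14-tetramethylheptadeca-3,6,11,14-tetraene | CC(C)/C=C(B(C1CCCCC1)C1CCCCC1)\C/C(C)=C/CC[C@H](C)/C=C(B(C1CCCCC1)C1CCCCC1)\C/C(C)=C/CCc1ccoc1
F2 | step 3 | (S)-citronellal hydrazone | C[C@@H](CCC=C(C)C)CC=NN
F3 | step 3 | (6S)-8,8-diiodo-2,6-dimethyloct-2-ene | C[C@@H](CCC=C(C)C)CC(I)I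
F4 | step 3 | (3S)-1-iodo-3,7-dimethylocta-1,6-diene | C[C@@H](CCC=C(C)C)C=CI
F5 | step 2 | (2E)-5-bromo-2-methylpent-2-en-1-ol | OC/C(C)=C/CCBr
F6 | step 2 | tert-butyl{[(2E)-5-bromo-2-methylpent-2-en-1-yl]oxy}dimethylsilane | CC(C)(C)[Si](C)(C)OC/C(C)=C/CCBr
F7 | step 2 | {(3E)-5-[(tert-butyldimethylsilyl)oxy]-4-methylpent-3-en-1-yl}zinc bromide | CC(C)(C)[Si](C)(C)OC/C(C)=C/CC[Zn]Br
F8 | step 2 | tert-butyl{[(2E)-5-(furan-3-yl)-2-methylpent-2-en-1-yl]oxy}dimethylsilane | CC(C)(C)[Si](C)(C)OC/C(C)=C/CCc1ccoc1
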